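(The data come from a simulation with constants of no real substance, noise included.)

What does a larger charge of free catalyst do to the rate of making product at 30% conversion?

the same everywhere: substrate 0.050 M; free catalyst 1.2 mM

| flask | coupling partner | remark |
|---|---|---|
| maple | 0.025 M | run made earlier |
| birch | 0.038 M | run made earlier |
| flask | 0.0500 M |  |

| run | time / min | product / % | substrate / % |
|---|---|---|---|
| maple | 10.0 | 0.7 | 93.3 |
| maple | 15.0 | 1.4 | 91.3 |
| maple | 20.0 | 3.6 | 87.5 |
| maple | 30.0 | 6.9 | 83.4 |
| maple | 50.0 | 10.3 | 76.6 |
| maple | 80.0 | 17.7 | 66.7 |
| maple | 120 | 26.9 | 56.9 |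
| birch | 15.0 | 2.1 | 90.8 |
| birch | 30.0 | 7.3 | 83.1 |
| birch | 50.0 | 14.1 | 74.5 |
| birch | 60.0 | 17.9 | 69.8 |
| birch | 80.0 | 25.3 | 64.6 |
| birch | 90.0 | 27.2 | 61.8 |
| birch | 120 | 34.6 | 55.1 |

(readings scatter by 1 percentage point)

- factor on the rate of making product when 30% of the substrate are converted if free catalyst is charged twice over
- factor on the rate when 30% of the substrate are converted if free catalyst is charged at 12 mM instead

- what was read earlier has a scatter of 1 percentage point, one standard deviation
- no earlier run changes the charge of free catalyst; that part of a forecast is a guess

I start from the substrate, whose first-order slope bends in both runs. In birch it is 0.00617 min⁻¹ up to 30.0 min and 0.00457 min⁻¹ from there to 120 min. The centres of these windows lie 60.0 min apart, and birch has 69.8% of its substrate left after 60.0 min, so that gap is about the time to 30% conversion. I fold this into one number: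

D = ln(early slope / late slope) = 0.301

This D is my clock number, the fall of the substrate's first-order slope, on a logarithmic scale, over about the time that 30% of the substrate takes; in birch the late slope reads 74.0% of the early one, and I take that fall as catalyst activity lost. Maple, with less coupling partner, gives 0.354, and with a scatter of 1 percentage point on each reading I don't read the two as different. But neither run changes the charge, so a loss that runs by time is my assumption.

I assume that the rate follows the catalyst, so that without loss a charge s times larger gives a gain of s. With loss by time, I reckon that the run, about s times shorter, loses about D/s. Joining the two ends: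

gain = s × exp[D(1 − 1/s)]

For a doubled charge I reckon 2.33.

The forecast gives 1.8 (1.2 to 2.2) and 6 (1.5 to 11), in its words “The runs cannot discriminate, so I shade below linear”.

The flask gives 2.24 for the doubled charge and 12.0 for 12 mM.

    substrate + free catalyst → free catalyst + open intermediate (k = 0.0950 M⁻¹ s⁻¹)
    coupling partner + catalyst intermediate → free catalyst + product (k = 0.660 M⁻¹ s⁻¹)
    free catalyst + open intermediate ⇌ catalyst intermediate (K = 36.0 M⁻¹, k = 9.40 M⁻¹ s⁻¹)
    free catalyst → spent catalyst (k = 6.30 × 10⁻⁵ s⁻¹)

The fit of the main steps alone answers the doubling with 2.00, and the flask holds 18.6% of its catalyst charge as spent catalyst after 1.00 h. On the 12 mM flask, s is 10.0, and D = 0.301 gives 13.1 against the simulated 12.0.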